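**Strategy.** Everything rests on cutting ring A at C8–C8a and at C4a–C5. Ring A bears an oxygen on each of the adjacent carbons C5, C6, C7 and C8, a C4O4 array that dimethyl squarate delivers intact, and C4a and C8a are simply the free C=C of a completed ring C pyranone. In a single operation the key step turns a cyclobutenone into the fully substituted benzenoid ring A: thermal opening to a dienylketene, then 6π closure onto the pyranone CH beside the ring oxygen. The precursor is the racemic tertiary alcohol made by adding 5-magnesiated 3-methoxy-2-(4-methoxyphenyl)-4-pyranone to dimethyl squarate.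

Key step: step 6

Remark: the target is achiral; the only stereocentre on the way, the carbinol carbon of cyclobutenone 9, is formed racemic and vanishes in step 6, and hydroquinone 12 is taken to be air-sensitive and is kept under argon until it is capped.

Step 1
Reactants: 1 3-hydroxy-4H-pyran-4-one
Product: 2 2-bromo-3-hydroxy-4H-pyran-4-one
Conditions: NBS (1.0 equiv), MeCN, 0 °C to rt
Reagents that add atoms: N-bromosuccinimide, O=C1CCC(=O)N1Br
Why: Electrophilic bromination of the enolised 1,2-dicarbonyl unit should go at C2, the enol β-carbon between the ring oxygen and C3–OH, which is the position that halogens take in kojic acid and related 3-hydroxy-4-pyranones.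

Step 2
Reactants: 2 2-bromo-3-hydroxy-4H-pyran-4-one
Product: 3 2-bromo-3-methoxy-4H-pyran-4-one
Conditions: MeI, K2CO3, acetone, rt
Reagents that add atoms: iodomethane, CI
Why: Williamson O-methylation of the acidic enolic hydroxyl should be clean at room temperature, where the vinylogous acyl bromide at C2 is not displaced.

Step 3
Reactants: 3 2-bromo-3-methoxy-4H-pyran-4-one; 4 (4-methoxyphenyl)boronic acid
Product: 5 3-methoxy-2-(4-methoxyphenyl)-4H-pyran-4-one
Conditions: Pd(PPh3)4 (3 mol %), K2CO3, 1,4-dioxane/H2O, 80 °C
Reagents that add atoms: none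
Why: Suzuki–Miyaura coupling at a β-bromo enone carbon, an especially easy oxidative addition for zerovalent palladium, should attach the aryl group at C2 and so complete ring C with its 2-aryl and 3-methoxy substituents.

Step 4
Reactants: 5 3-methoxy-2-(4-methoxyphenyl)-4H-pyran-4-one
Product: 6 5-iodo-3-methoxy-2-(4-methoxyphenyl)-4H-pyran-4-one
Conditions: I2 (0.6 equiv), (NH4)2Ce(NO3)6 (1.1 equiv), MeCN, 60 °C
Reagents that add atoms: iodine, II
Why: Oxidative electrophilic iodination (I2 with the tetravalent cerium salt) should take C5, the only free α-carbon of the vinylogous ester and the counterpart of C3 in chromones and flavones, which are iodinated there under these conditions while a carbonyl-conjugated methoxyphenyl ring is left alone.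

Step 5
Reactants: 6 5-iodo-3-methoxy-2-(4-methoxyphenyl)-4H-pyran-4-one; 7 dimethyl squarate
Product: 9 4-hydroxy-2,3-dimethoxy-4-[5-methoxy-6-(4-methoxyphenyl)-4-oxo-4H-pyran-3-yl]cyclobut-2-en-1-one (racemic), via pyranonylmagnesium chloride 8 (not isolated)
Conditions: i-PrMgCl·LiCl (1.05 equiv), THF, −40 °C; then 7 (1.3 equiv), THF, −78 °C; aq NH4Cl
Reagents that add atoms: none
Why: Iodine–magnesium exchange of the electron-poor alkenyl iodide is fast at −40 °C and the resulting Grignard reagent should add 1,2 to one carbonyl of the symmetrical squarate ester (Grignard addition), so only one constitutional isomer can form; the new carbinol stereocentre arises racemic, which is immaterial because step 6 erases it.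

Step 6
Reactants: 9 4-hydroxy-2,3-dimethoxy-4-[5-methoxy-6-(4-methoxyphenyl)-4-oxo-4H-pyran-3-yl]cyclobut-2-en-1-one
Product: 12 5,8-dihydroxy-3,6,7-trimethoxy-2-(4-methoxyphenyl)-4H-chromen-4-one, via dienylketene 10 (not isolated), via 8aH-dienone tautomer 11 (not isolated)
Conditions: degassed PhMe (0.02 M), 110 °C, Ar; concentrated under Ar and used at once
Reagents that add atoms: none
Why: Heat opens the cyclobutenone by a conrotatory 4π electrocyclic cleavage of the bond between the carbonyl carbon and the carbinol carbon, giving the dienylketene 10, whose ketene carbon (future C8) then bonds to the pyranone CH beside the ring oxygen (future C8a) in a thermal disrotatory 6π electrocyclisation; enolisation of the dienone 11 should deliver the aromatic hydroquinone. The closest known reaction type is the Moore rearrangement of squarate-derived 4-alkenyl-, 4-aryl- and 4-heteroaryl-4-hydroxycyclobutenones to hydroquinones, which also closes onto a CH next to the heteroatom in furyl and thienyl cases, so the pyranonyl group is a new substituent within a known substrate class. Ring A, a six-membered carbocycle, is closed in the 6π electrocyclic mode through the one new bond C8–C8a, with ring C carried through unchanged. No lasting stereocentre is created: the carbinol centre of 9 disappears on ring opening and the sp3 C8a of 11 on tautomerisation. The step needs outward rotation of the hydroxyl (torquoselectivity), which its donor character secures and which swings the pyranone C=C to the ketene side, and it needs closure at one site only, which is guaranteed because the four-membered ring sits on the pyranone carbon that becomes C4a, whose only CH neighbour is the future C8a.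

Step 7
Reactants: 12 5,8-dihydroxy-3,6,7-trimethoxy-2-(4-methoxyphenyl)-4H-chromen-4-one
Product: 14 3,5,6,7,8-pentamethoxy-2-(4-methoxyphenyl)-4H-chromen-4-one (3-methoxytangeretin), via 5-hydroxy-8-methoxy intermediate 13 (not isolated)
Conditions: Me2SO4 (6 equiv), K2CO3 (8 equiv), acetone, reflux, Ar
Reagents that add atoms: dimethyl sulfate, COS(=O)(=O)OC
Why: Exhaustive Williamson O-methylation with Me2SO4 and K2CO3 in refluxing acetone, the classical way to methylate 5,8-dihydroxyflavones including the hydrogen-bonded 5-OH, should cap the free 8-OH first and the chelated 5-OH on prolonged heating, while argon keeps the electron-rich hydroquinone from oxidising to the quinone beforehand.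

**Compound list**

1 | 3-hydroxy-4H-pyran-4-one | O=c1ccocc1O | starting material
2 | 2-bromo-3-hydroxy-4H-pyran-4-one | O=c1ccoc(Br)c1O | intermediate
3 | 2-bromo-3-methoxy-4H-pyran-4-one | COc1c(Br)occc1=O | intermediate
4 | (4-methoxyphenyl)boronic acid | COc1ccc(cc1)B(O)O | starting material
5 | 3-methoxy-2-(4-methoxyphenyl)-4H-pyran-4-one | COc1ccc(cc1)-c1occc(=O)c1OC | intermediate
6 | 5-iodo-3-methoxy-2-(4-methoxyphenyl)-4H-pyran-4-one | COc1ccc(cc1)-c1occ(I)c(=O)c1OC | intermediate
7 | dimethyl squarate (3,4-dimethoxycyclobut-3-ene-1,2-dione) | COC1=C(OC)C(=O)C1=O | starting material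
8 | [5-methoxy-6-(4-methoxyphenyl)-4-oxo-4H-pyran-3-yl]magnesium chloride (not isolated) | COc1ccc(cc1)-c1occ([Mg]Cl)c(=O)c1OC | intermediate
9 | 4-hydroxy-2,3-dimethoxy-4-[5-methoxy-6-(4-methoxyphenyl)-4-oxo-4H-pyran-3-yl]cyclobut-2-en-1-one (racemic) | COc1ccc(cc1)C1=C(OC)C(=O)C(=CO1)C1(O)C(OC)=C(OC)C1=O | intermediate
10 | (3Z)-4-hydroxy-2,3-dimethoxy-4-[5-methoxy-6-(4-methoxyphenyl)-4-oxo-4H-pyran-3-yl]buta-1,3-dien-1-one (dienylketene, not isolated) | O=C=C(OC)/C(OC)=C(/O)c1coc(-c2ccc(OC)cc2)c(OC)c1=O | intermediate
11 | 5-hydroxy-3,6,7-trimethoxy-2-(4-methoxyphenyl)-4H-chromene-4,8(8aH)-dione (racemic, not isolated) | COc1ccc(cc1)C1=C(OC)C(=O)C2=C(O)C(OC)=C(OC)C(=O)C2O1 | intermediate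
12 | 5,8-dihydroxy-3,6,7-trimethoxy-2-(4-methoxyphenyl)-4H-chromen-4-one | COc1ccc(-c2oc3c(O)c(OC)c(OC)c(O)c3c(=O)c2OC)cc1 | intermediate
13 | 5-hydroxy-3,6,7,8-tetramethoxy-2-(4-methoxyphenyl)-4H-chromen-4-one (not isolated) | COc1ccc(-c2oc3c(OC)c(OC)c(OC)c(O)c3c(=O)c2OC)cc1 | intermediate
14 | 3-methoxytangeretin, 3,5,6,7,8-pentamethoxy-2-(4-methoxyphenyl)-4H-chromen-4-one | COc1ccc(-c2oc3c(OC)c(OC)c(OC)c(OC)c3c(=O)c2OC)cc1 | target

**Totals**

Total steps: 7. Longest linear sequence: 7 steps (1 to 14).

**Steps most likely to fail**

Step 6. The 6π closure onto the electron-poor pyranone C=C may be slow. The ketene forms reversibly and could then drain through the minor inward rotation of the hydroxyl into lactonisation to a butenolide, and the hydroquinone may oxidise to the quinone during isolation. The fallback sets out from 9 and comes back at 14. The tertiary hydroxyl is methylated (MeI, Ag2O, MeCN, rt) to 2,3,4-trimethoxy-4-[5-methoxy-6-(4-methoxyphenyl)-4-oxo-4H-pyran-3-yl]cyclobut-2-en-1-one F1. Heating this ether in degassed p-xylene at 140 °C should open it to (3Z)-2,3,4-trimethoxy-4-[5-methoxy-6-(4-methoxyphenyl)-4-oxo-4H-pyran-3-yl]buta-1,3-dien-1-one F2, close that to 3,5,6,7-tetramethoxy-2-(4-methoxyphenyl)-4H-chromene-4,8(8aH)-dione F3, and tautomerise it to 8-hydroxy-3,5,6,7-tetramethoxy-2-(4-methoxyphenyl)-4H-chromen-4-one F4. One methylation of the unhindered 8-OH (MeI, K2CO3, acetone) then gives 14. This is the ring expansion of 4-alkoxy-4-arylcyclobutenones to monoprotected hydroquinones, and it changes the design in two ways. An ether cannot lactonise, so ring opening stays reversible until the electrocyclisation takes place. The product is a monophenol that cannot become a quinone and already carries the hard-to-methylate 5-oxygen as its methyl ether.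

Step 5. The magnesiated pyranone 8 may fragment by β-elimination of the ring oxygen (ring opening to an ynone enolate), or it may attack the carbonyl group of unreacted 6 before it reaches 7. The fallback sets out from 6 and comes back at 9. Zinc insertion (Zn dust, LiCl, THF, 25 °C) should turn 6 into [5-methoxy-6-(4-methoxyphenyl)-4-oxo-4H-pyran-3-yl]zinc iodide F5, a covalent, non-basic reagent that tolerates the pyranone carbonyl and does not eliminate. Its addition to the strained dione 7 is then driven by MgCl2 as Lewis acid (THF, 0 °C to rt), and aq NH4Cl work-up gives 9.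

Step 4. Iodination may spill over to the methoxyphenyl ring (ortho to its methoxy group) or stop short, giving mixtures that are hard to separate. The fallback sets out from 3 and comes back at 6; it places the halogen on the pyranone before the aryl group exists. NBS (MeCN, 60 °C) should brominate 3 at C5 to 2,5-dibromo-3-methoxy-4H-pyran-4-one F6. Suzuki–Miyaura coupling with one equivalent of 4 (Pd(PPh3)4, K2CO3, 1,4-dioxane/H2O, 60 °C) should take only the C2 bromide, the β-bromo enone site that reacts first in α,β-dihalo enones, giving 5-bromo-3-methoxy-2-(4-methoxyphenyl)-4H-pyran-4-one F7. Copper-catalysed halogen exchange (NaI, copper monoiodide CuI, trans-N,N'-dimethylcyclohexane-1,2-diamine, 1,4-dioxane, 110 °C) then gives 6.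

**Further compounds**

F1 | step 6 | 2,3,4-trimethoxy-4-[5-methoxy-6-(4-methoxyphenyl)-4-oxo-4H-pyran-3-yl]cyclobut-2-en-1-one (racemic) | COc1ccc(cc1)C1=C(OC)C(=O)C(=CO1)C1(OC)C(OC)=C(OC)C1=O
F2 | step 6 | (3Z)-2,3,4-trimethoxy-4-[5-methoxy-6-(4-methoxyphenyl)-4-oxo-4H-pyran-3-yl]buta-1,3-dien-1-one | O=C=C(OC)/C(OC)=C(/OC)c1coc(-c2ccc(OC)cc2)c(OC)c1=O
F3 | step 6 | 3,5,6,7-tetramethoxy-2-(4-methoxyphenyl)-4H-chromene-4,8(8aH)-dione (racemic) | COc1ccc(cc1)C1=C(OC)C(=O)C2=C(OC)C(OC)=C(OC)C(=O)C2O1
F4 | step 6 | 8-hydroxy-3,5,6,7-tetramethoxy-2-(4-methoxyphenyl)-4H-chromen-4-one | COc1ccc(-c2oc3c(O)c(OC)c(OC)c(OC)c3c(=O)c2OC)cc1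
F5 | step 5 | [5-methoxy-6-(4-methoxyphenyl)-4-oxo-4H-pyran-3-yl]zinc iodide | COc1ccc(cc1)-c1occ([Zn]I)c(=O)c1OC
F6 | step 4 | 2,5-dibromo-3-methoxy-4H-pyran-4-one | COc1c(Br)occ(Br)c1=O
F7 | step 4 | 5-bromo-3-methoxy-2-(4-methoxyphenyl)-4H-pyran-4-one | COc1ccc(cc1)-c1occ(Br)c(=O)c1OC
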